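1. I have 5 questions to answer, all about the share of target in target plus isomer (the selectivity).

1. the set-up with the highest share of target in all that became target or isomer of the product, at the outlet or at the end ("none" if the first two lie within 2 percentage points) (grey / green / ochre / violet / none)
2. share of target in all that became target or isomer of the product, at the outlet or at the end, grey
3. share of target in all that became target or isomer of the product, at the outlet or at the end, green
4. share of target in all that became target or isomer of the product, at the outlet or at the end, ochre
5. share of target in all that became target or isomer of the product, at the outlet or at the end, violet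

| flask | substrate | partner | free catalyst | remark | time |
|---|---|---|---|---|---|
| oak | 0.10 M | 0.090 M | 59 µM | run made earlier |  |
| birch | 0.050 M | 0.090 M | 59 µM | run made earlier |  |
| elm | 0.075 M | 0.090 M | 59 µM | run made earlier |  |
| ash | 0.10 M | 0.14 M | 59 µM | run made earlier |  |
| grey | 0.10 M (fed, over 8.00 h) | 0.0900 M | 59 µM | all but substrate at the start; substrate goes in evenly over 8.00 h, the run ends at 10 h | 10 h |
| green | 0.10 M | 0.0900 M | 59 µM | a closed flask charged with all of it at once and left for 10 h | 10 h |
| ochre | 0.10 M | 0.0900 M | 59 µM | one stirred flow tank at steady state, fed with the mixture as stated, mean residence time 10 h |  |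
| violet | 0.10 M | 0.0900 M | 59 µM | a tube with plug flow, the mixed feed as stated, residence time 10 h | 10 h |

- oak (time / h: target / %, isomer of the product / %): 2.50: 26.0, 14.5; 5.00: 13.9, 12.8; 8.00: 8.2, 10.5; 10.0: 6.1, 10.7
- birch (time / h: target / %, isomer of the product / %): 1.33: 37.9, 16.1; 4.00: 14.4, 14.5; 6.00: 7.8, 13.0; 10.0: 3.7, 9.1
- elm (time / h: target / %, isomer of the product / %): 1.33: 36.6, 15.1; 4.00: 15.6, 14.3; 6.00: 9.9, 12.6; 10.0: 4.9, 9.0
- ash (time / h: target / %, isomer of the product / %): 2.50: 31.2, 18.7; 5.00: 16.9, 16.3; 8.00: 10.7, 13.9; 10.0: 7.6, 11.4

(standard deviation of a reading: 0.5 percentage points)

- the stated concentrations are those of everything mixed, before any reaction; amounts are the same in each set-up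
- the feed brings no volume worth counting
- the earlier runs were made in a closed, stirred flask

2. Time comes first. In the oak run the readings put the crossing at 5.75 h. This crossover age t× is the time after charging at which target and isomer stand equal, with ln(target/isomer) interpolated between the readings on either side. Before it target leads; after it isomer leads.

3. Next comes c(substrate). By hand, birch gives 3.98 h. So going from 0.050 M to 0.10 M moves t× later.

4. Then c(partner). By hand, ash gives 5.36 h. That is 0.390 h from oak, and with readings good to 0.5 percentage points I count it as no shift.

5. c(free catalyst) is 59 µM in oak, birch, elm and ash, so these runs show me no effect of it.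

6. Last comes the vessel. Green and violet share one history, 10 h of age, which is past t×. Oak's last reading gives a share of 36.3 %. Grey takes its substrate over 8.00 h with partner present from the start, so I do not carry oak's t× over to grey. In ochre, 43.7 % of the outflow is younger than t×, while green and violet stand wholly at 10 h, so I rank ochre above green and violet, without a number of my own. I leave grey's place open.

7. The forecast also names ochre, with grey 47 %, green 38 %, ochre 54 % and violet 38 %. It says: “Ochre has an exponential age spread, with much young material.”

8. The flasks give grey 48.4 %, green 41.4 %, ochre 74.5 % and violet 41.4 %. Ochre is best, 20 points above the forecast.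

    substrate + partner ⇌ isomer of the product (K = 28.0 /M, k = 0.0520 /M/min)
    partner → decomposed reagent (k = 0.0220 /min)
    substrate + partner ⇌ target (K = 56.0 /M, k = 2.60 /M/min)
    free catalyst → spent catalyst (k = 0.0330 /min)
    target + free catalyst ⇌ isomer of the product + free catalyst, rate k5*[free catalyst]*[target] forward; the back reaction follows from the equilibrium constant (k = 270 /M/min)

9. Ochre's target leads although its residence time is past t×. Partner's half-life by its decomposition alone is 0.53 h, far shorter than t×. Violet, past t×, has isomer ahead, as oak's crossing says. Grey ends with more isomer, 1.17 %, than target, 1.10 %, of the substrate charged.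

All runs are calculated from invented constants; the scatter is artificial.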